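The readings stem from a simulated flask for an exercise; scatter was added.

**The flask.** Starting material enters the flask in 4 portions while the reagent sits in a second phase.

| flask | starting material | reagent in the second phase | remark | time | volume of the second phase over the first |
|---|---|---|---|---|---|
| theta | 0.64 M (in portions, 4) | 0.86 M | run made earlier; portions every 25 min |  |  |
| gamma | 0.64 M (in portions, 4) | 1.9 M | run made earlier; portions every 25 min |  |  |
| beta | 0.32 M (in portions, 4) | 1.28 M | run made earlier; portions every 25 min |  |  |
| flask | 0.64 M (in portions, 4) | 1.28 M | the portions of starting material follow each other after 25 min, the first at the start | 4.0 h | 2.0 |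

| run | time / h | product / % | starting material / % |
|---|---|---|---|
| theta | 0.333 | 2 | 20 |
| theta | 0.667 | 4 | 45 |
| theta | 1.00 | 9 | 67 |
| theta | 1.33 | 15 | 85 |
| theta | 1.50 | 20 | 83 |
| theta | 2.00 | 27 | 69 |
| theta | 2.50 | 39 | 65 |
| gamma | 0.333 | 3 | 23 |
| gamma | 0.667 | 9 | 43 |
| gamma | 1.00 | 18 | 56 |
| gamma | 1.33 | 31 | 69 |
| gamma | 1.50 | 38 | 63 |
| gamma | 2.00 | 53 | 47 |
| gamma | 2.50 | 63 | 34 |
| beta | 0.200 | 1 | 26 |
| beta | 0.333 | 0 | 27 |
| beta | 0.667 | 9 | 43 |
| beta | 1.33 | 25 | 75 |
| beta | 2.50 | 62 | 39 |

(each reading ± 1.5 percentage points)

- the species that holds most of what was charged as starting material, at 4.0 h (product / starting material)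
- the largest share itself, whichever of these holds it, in percent of the starting material charged

- in the second phase: reagent in the second phase; everything else is in the first
- charges count per volume of the first phase; a concentration in a rate is the amount of a species over the volume of its own phase; every rate counts per litre of the first phase
- the numbers in the tables scatter with a standard deviation of 1.5 percentage points
- the earlier runs hold the two phases in the same ratio of volumes as the flask asked about
- a reading or a percentage of product counts all its forms, free or not
- percentages count the whole charge, also what has not yet gone in

**The puzzle.** Take k, the pseudo-first-order decay constant of starting material after the last portion, between the readings at 1.33 h and 2.50 h. It reads 0.229 h⁻¹ in theta and 0.605 h⁻¹ in gamma. But gamma holds 2.21 times the reagent of theta, and its k is 2.64 times as large.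

**Clearing it.** Assume each product takes one reagent, and subtract the mean product of that window from the charge. That leaves 0.687 M in theta and 1.60 M in gamma, a ratio of 2.33. Now divide: the two runs read 0.333 L mol⁻¹ h⁻¹ and 0.378 L mol⁻¹ h⁻¹, close within the scatter. Their mean, 0.356 L mol⁻¹ h⁻¹, is κ, the decay constant per molar of reagent left. Keep κ to this charge: beta, at half of it, reads 0.490 L mol⁻¹ h⁻¹, higher.

**My reckoning.** Start the flask at 77.0% starting material at 1.33 h, midway between theta and gamma. Using the reagent left at that moment, 26.2% remains at 4.0 h. Put that answer back, taking mean product over the stretch: 30.6% remains, so product stands near 69.4%.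

**The forecast.** It says product at 73%, holding that “the rate is about first order in reagent”. That is above my figure.

**The result.** The flask gives product at 68.0%, idle adduct counted in.

    reagent in the reaction phase + product ⇌ idle adduct, settled at all times (K = 18.0 L mol⁻¹)
    starting material + reagent in the reaction phase → product (k = 1.60 L mol⁻¹ h⁻¹)
    reagent in the reaction phase ⇌ reagent in the second phase, rate k3*([reagent in the reaction phase] - [reagent in the second phase]/K3) per volume of the first phase (partition coefficient = 0.350, kL = 0.320 h⁻¹)

**Carrying κ.** Part of the gap to full conversion comes from the time given, acting together with the bottleneck of the uptake of reagent in the second phase as reagent in the reaction phase: the flask holds 68.0% product, against >99.9% when left until 40.0 h and 82.5% without the bottleneck. Now use κ on the flask at 4.0 h: the reagent left gives k of 0.301 h⁻¹. Run on from 32% to the neighbour read at 10 h, that k leaves 5.27%. Go round again with mean product: 6.33%. That neighbour holds 7.0% starting material.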